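Ring C (C1–O to ring B, C2–O to ring D, hydroxyls at C3 and C5, hydrogens at C4 and C6) is disconnected at C1–C6 and C4–C5. A Danheiser benzannulation should build this 1,2,3,5-tetraoxygenated ring in one operation from a four-carbon cyclobutenone (C1–C4, already holding the crowded C2–O–ring D ether and the C3 oxygen) and ethoxyethyne (C5, C6), releasing C1 as the only free phenol. The precursor is racemic 4-aryloxy-3-ethoxycyclobut-2-en-1-one, whose aryl group is the permethylated ring D–ring E unit, made from an aryloxyketene and ethoxyethyne. Ring B, with ring A attached, then enters by SNAr and a double Baeyer–Villiger (Dakin-type) oxidation.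

Key step: step 6

Remark on notation: ArO stands for the 3,5-dimethoxy-4-(3,4,5-trimethoxyphenoxy)phenoxy group (permethylated rings D and E).
Remark on design: the two-carbon partner of the key step is ethoxyethyne, so the C5 oxygen arrives as an ethyl ether; the alkyne is purchasable, the ether is inert to the carbonate and fluoride of step 9, and it falls with all other alkyl ethers in step 11.
Assumption: 5-bromo-2-fluoroisophthalaldehyde 17 and 2,4,6-trimethoxyphenol 19 are taken as catalogue compounds; 17 would otherwise follow from 5-bromo-2-fluoro-1,3-dimethylbenzene by fourfold benzylic bromination and hydrolysis.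

Step 1
Reactants: 1 syringaldehyde; 2 5-bromo-1,2,3-trimethoxybenzene
Product: 3 3,5-dimethoxy-4-(3,4,5-trimethoxyphenoxy)benzaldehyde
Conditions: CuI (10 mol%), picolinic acid (20 mol%), K3PO4, DMSO, 100 °C, argon
Reagents that add atoms: none
Why: Ligand-accelerated Ullmann diaryl ether coupling, in which the picolinate-bound copper catalyst tolerates the two ortho methoxy groups of the phenoxide and the aldehyde is inert to K3PO4 in DMSO.

Step 2
Reactants: 3 3,5-dimethoxy-4-(3,4,5-trimethoxyphenoxy)benzaldehyde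
Product: 5 3,5-dimethoxy-4-(3,4,5-trimethoxyphenoxy)phenol, via aryl formate 4 (not isolated)
Conditions: mCPBA, CH2Cl2, 0 °C to rt; then K2CO3 (cat.), MeOH, rt
Reagents that add atoms: 3-chloroperoxybenzoic acid (mCPBA), OOC(=O)c1cccc(Cl)c1
Why: Baeyer–Villiger (Dakin-type) oxidation, in which the aryl group para to the aryloxy donor migrates in preference to hydride and the resulting formate is cleaved by mild methanolysis.

Step 3
Reactants: 5 3,5-dimethoxy-4-(3,4,5-trimethoxyphenoxy)phenol; 6 bromoacetic acid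
Product: 7 2-[3,5-dimethoxy-4-(3,4,5-trimethoxyphenoxy)phenoxy]acetic acid
Conditions: NaOH (3.5 equiv), H2O/THF, 70 °C, nitrogen; then HCl to pH 1
Reagents that add atoms: none
Why: Williamson ether synthesis, the unhindered phenoxide displacing bromide from bromoacetate by SN2 while the solvated carboxylate is a far poorer nucleophile.

Step 4
Reactants: 7 2-[3,5-dimethoxy-4-(3,4,5-trimethoxyphenoxy)phenoxy]acetic acid
Product: 8 2-[3,5-dimethoxy-4-(3,4,5-trimethoxyphenoxy)phenoxy]acetyl chloride
Conditions: (COCl)2, DMF (cat.), CH2Cl2, 0 °C to rt; evaporate, use crude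
Reagents that add atoms: oxalyl chloride, O=C(Cl)C(=O)Cl
Why: Vilsmeier-catalysed acid chloride formation, which is neutral enough to leave the aryl methyl ethers and the electron-rich rings untouched.

Step 5
Reactants: 8 2-[3,5-dimethoxy-4-(3,4,5-trimethoxyphenoxy)phenoxy]acetyl chloride; 9 ethoxyethyne
Product: 11 4-[3,5-dimethoxy-4-(3,4,5-trimethoxyphenoxy)phenoxy]-3-ethoxycyclobut-2-en-1-one (racemic), via aryloxyketene 10 (not isolated)
Conditions: 9 (3 equiv), Et3N (1.3 equiv, slow addition), CH2Cl2, 0 °C to rt; chromatography on Et3N-deactivated silica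
Reagents that add atoms: none
Why: Dehydrochlorination gives the aryloxyketene, which should undergo the ketene–ynol ether [2+2] cycloaddition with the nucleophilic CH carbon of the alkyne bonding to the ketene carbonyl carbon; the C4 stereocentre forms as a racemate and is erased in step 6.

Step 6
Reactants: 11 4-ArO-3-ethoxycyclobut-2-en-1-one (racemic); 9 ethoxyethyne
Product: 16 2-[3,5-dimethoxy-4-(3,4,5-trimethoxyphenoxy)phenoxy]-3,5-diethoxyphenol, via vinylketene 12 (not isolated), via vinylcyclobutenone 13 (not isolated), via dienylketene 14 (not isolated), via cyclohexadienone 15 (not isolated)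
Conditions: 9 (4 equiv), toluene, 85 °C, sealed tube, argon
Reagents that add atoms: none
Why: On heating, 11 should open by a conrotatory 4π electrocyclic reaction (the aryloxy donor turning outward) to vinylketene 12, whose ketene C=C bond adds ethoxyethyne in a [2+2] cycloaddition to give 13; a second 4π opening gives dienylketene 14, which cyclises to dienone 15 and tautomerises to phenol 16. The closest known reaction type is the Danheiser benzannulation of cyclobutenones with alkynyl ethers, of which this is a direct case. Ring C is closed by a thermal disrotatory 6π electrocyclisation that joins C1 to C2, after C1–C6 and C4–C5 have been formed in the [2+2] step. No stereocentre is created, and the racemic C4 centre of 11 ends as the aromatic carbon C2. The regiochemistry required, C5 oxygen meta to the C1 hydroxyl, is secured by the polarisation of the ynol ether, whose nucleophilic CH carbon bonds to the electrophilic ketene carbon, while the aryloxy and ethoxy groups keep the adjacent positions they hold in 11. Excess alkyne and a temperature below the retro-ene threshold of ethoxyethyne should keep the vinylketene from acylating the product phenol.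

Step 7
Reactants: 17 5-bromo-2-fluoroisophthalaldehyde
Product: 18 2,2'-(5-bromo-2-fluoro-1,3-phenylene)bis(1,3-dioxolane)
Conditions: ethylene glycol (3 equiv), p-TsOH (cat.), toluene, reflux, Dean–Stark trap
Reagents that add atoms: ethylene glycol, OCCO
Why: Acid-catalysed acetalisation with azeotropic removal of water masks both formyl groups, which switches off SNAr at the C–F bond during the copper coupling that follows.

Step 8
Reactants: 18 2,2'-(5-bromo-2-fluoro-1,3-phenylene)bis(1,3-dioxolane); 19 2,4,6-trimethoxyphenol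
Product: 21 2-fluoro-5-(2,4,6-trimethoxyphenoxy)isophthalaldehyde, via bis(dioxolane) diaryl ether 20 (not isolated)
Conditions: CuI (10 mol%), picolinic acid (20 mol%), K3PO4, DMSO, 90 °C, argon; then 2 M HCl, THF, rt
Reagents that add atoms: water, O
Why: Ullmann diaryl ether coupling at the unhindered C–Br bond (the fluoride is not activated while the aldehydes are acetals), followed by acid hydrolysis of the two dioxolanes.

Step 9
Reactants: 16 2-ArO-3,5-diethoxyphenol; 21 2-fluoro-5-(2,4,6-trimethoxyphenoxy)isophthalaldehyde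
Product: 22 2-(2-ArO-3,5-diethoxyphenoxy)-5-(2,4,6-trimethoxyphenoxy)isophthalaldehyde
Conditions: K2CO3 (1.5 equiv), DMF, 50 °C
Reagents that add atoms: none
Why: SNAr by addition–elimination, the fluoride flanked by two ortho formyl groups being displaced by the phenoxide of 16 through a Meisenheimer adduct, so the crowded ring B–ring C ether forms without a metal and all alkyl ethers are inert to fluoride and carbonate.

Step 10
Reactants: 22 2-(2-ArO-3,5-diethoxyphenoxy)-5-(2,4,6-trimethoxyphenoxy)isophthalaldehyde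
Product: 24 2-(2-ArO-3,5-diethoxyphenoxy)-5-(2,4,6-trimethoxyphenoxy)benzene-1,3-diol, via bis-formate 23 (not isolated)
Conditions: mCPBA (3 equiv), CH2Cl2, 0 °C to rt; then K2CO3 (cat.), MeOH, 0 °C
Reagents that add atoms: 3-chloroperoxybenzoic acid (mCPBA), OOC(=O)c1cccc(Cl)c1
Why: Twofold Baeyer–Villiger (Dakin-type) oxidation, each formyl group lying ortho to an aryloxy donor so that aryl migration should beat hydride migration, and methanolysis of the two formates gives the ring B hydroxyls that flank the ether to ring C.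

Step 11
Reactants: 24 2-(2-ArO-3,5-diethoxyphenoxy)-5-(2,4,6-trimethoxyphenoxy)benzene-1,3-diol
Product: 25 2-{2-[3,5-dihydroxy-4-(3,4,5-trihydroxyphenoxy)phenoxy]-3,5-dihydroxyphenoxy}-5-(2,4,6-trihydroxyphenoxy)benzene-1,3-diol (target)
Conditions: BBr3 (25 equiv), CH2Cl2, −78 °C to rt; then H2O, 0 °C, argon
Reagents that add atoms: none
Why: Lewis acid ether dealkylation, BBr3 binding each alkyl aryl ether oxygen and bromide cleaving the O–alkyl bond by SN2, which removes eight methyl and two ethyl groups while the diaryl ether bonds offer no alkyl carbon to attack.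

Compound list
1 | syringaldehyde (4-hydroxy-3,5-dimethoxybenzaldehyde) | COc1cc(C=O)cc(OC)c1O | starting material
2 | 5-bromo-1,2,3-trimethoxybenzene | COc1cc(Br)cc(OC)c1OC | starting material
3 | 3,5-dimethoxy-4-(3,4,5-trimethoxyphenoxy)benzaldehyde | O=Cc1cc(OC)c(Oc2cc(OC)c(OC)c(OC)c2)c(OC)c1 | intermediate
4 | 3,5-dimethoxy-4-(3,4,5-trimethoxyphenoxy)phenyl formate | O=COc1cc(OC)c(Oc2cc(OC)c(OC)c(OC)c2)c(OC)c1 | intermediate
5 | 3,5-dimethoxy-4-(3,4,5-trimethoxyphenoxy)phenol | Oc1cc(OC)c(Oc2cc(OC)c(OC)c(OC)c2)c(OC)c1 | intermediate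
6 | bromoacetic acid | OC(=O)CBr | starting material
7 | 2-[3,5-dimethoxy-4-(3,4,5-trimethoxyphenoxy)phenoxy]acetic acid | OC(=O)COc1cc(OC)c(Oc2cc(OC)c(OC)c(OC)c2)c(OC)c1 | intermediate
8 | 2-[3,5-dimethoxy-4-(3,4,5-trimethoxyphenoxy)phenoxy]acetyl chloride | ClC(=O)COc1cc(OC)c(Oc2cc(OC)c(OC)c(OC)c2)c(OC)c1 | intermediate
9 | ethoxyethyne | CCOC#C | starting material
10 | 2-ArO-ethen-1-one (aryloxyketene) | O=C=COc1cc(OC)c(Oc2cc(OC)c(OC)c(OC)c2)c(OC)c1 | intermediate
11 | 4-[3,5-dimethoxy-4-(3,4,5-trimethoxyphenoxy)phenoxy]-3-ethoxycyclobut-2-en-1-one (racemic) | CCOC1=CC(=O)C1Oc1cc(OC)c(Oc2cc(OC)c(OC)c(OC)c2)c(OC)c1 | intermediate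
12 | (3Z)-4-ArO-3-ethoxybuta-1,3-dien-1-one (vinylketene) | O=C=C/C(OCC)=C/Oc1cc(OC)c(Oc2cc(OC)c(OC)c(OC)c2)c(OC)c1 | intermediate
13 | 4-[(Z)-2-ArO-1-ethoxyethenyl]-3-ethoxycyclobut-2-en-1-one (racemic) | CCOC1=CC(=O)C1/C(OCC)=C/Oc1cc(OC)c(Oc2cc(OC)c(OC)c(OC)c2)c(OC)c1 | intermediate
14 | (3E,5Z)-6-ArO-3,5-diethoxyhexa-1,3,5-trien-1-one (dienylketene) | O=C=C/C(OCC)=C\C(OCC)=C\Oc1cc(OC)c(Oc2cc(OC)c(OC)c(OC)c2)c(OC)c1 | intermediate
15 | 6-ArO-3,5-diethoxycyclohexa-2,4-dien-1-one (racemic) | O=C1C=C(OCC)C=C(OCC)C1Oc1cc(OC)c(Oc2cc(OC)c(OC)c(OC)c2)c(OC)c1 | intermediate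
16 | 2-[3,5-dimethoxy-4-(3,4,5-trimethoxyphenoxy)phenoxy]-3,5-diethoxyphenol | CCOc1cc(OCC)cc(O)c1Oc1cc(OC)c(Oc2cc(OC)c(OC)c(OC)c2)c(OC)c1 | intermediate
17 | 5-bromo-2-fluoroisophthalaldehyde | O=Cc1cc(Br)cc(C=O)c1F | starting material
18 | 2,2'-(5-bromo-2-fluoro-1,3-phenylene)bis(1,3-dioxolane) | Fc1c(C2OCCO2)cc(Br)cc1C1OCCO1 | intermediate
19 | 2,4,6-trimethoxyphenol | COc1cc(OC)c(O)c(OC)c1 | starting material
20 | 2,2'-[2-fluoro-5-(2,4,6-trimethoxyphenoxy)-1,3-phenylene]bis(1,3-dioxolane) | COc1cc(OC)c(Oc2cc(C3OCCO3)c(F)c(C3OCCO3)c2)c(OC)c1 | intermediate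
21 | 2-fluoro-5-(2,4,6-trimethoxyphenoxy)isophthalaldehyde | COc1cc(OC)c(Oc2cc(C=O)c(F)c(C=O)c2)c(OC)c1 | intermediate
22 | 2-(2-ArO-3,5-diethoxyphenoxy)-5-(2,4,6-trimethoxyphenoxy)isophthalaldehyde | CCOc1cc(OCC)cc(Oc2c(C=O)cc(Oc3c(OC)cc(OC)cc3OC)cc2C=O)c1Oc1cc(OC)c(Oc2cc(OC)c(OC)c(OC)c2)c(OC)c1 | intermediate
23 | 2-(2-ArO-3,5-diethoxyphenoxy)-5-(2,4,6-trimethoxyphenoxy)-1,3-phenylene diformate | CCOc1cc(OCC)cc(Oc2c(OC=O)cc(Oc3c(OC)cc(OC)cc3OC)cc2OC=O)c1Oc1cc(OC)c(Oc2cc(OC)c(OC)c(OC)c2)c(OC)c1 | intermediate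
24 | 2-(2-ArO-3,5-diethoxyphenoxy)-5-(2,4,6-trimethoxyphenoxy)benzene-1,3-diol | CCOc1cc(OCC)cc(Oc2c(O)cc(Oc3c(OC)cc(OC)cc3OC)cc2O)c1Oc1cc(OC)c(Oc2cc(OC)c(OC)c(OC)c2)c(OC)c1 | intermediate
25 | 2-{2-[3,5-dihydroxy-4-(3,4,5-trihydroxyphenoxy)phenoxy]-3,5-dihydroxyphenoxy}-5-(2,4,6-trihydroxyphenoxy)benzene-1,3-diol (CNP0227069.0) | Oc1cc(O)c(Oc2cc(O)c(Oc3cc(O)cc(O)c3Oc3cc(O)c(Oc4cc(O)c(O)c(O)c4)c(O)c3)c(O)c2)c(O)c1 | target

Total step count: 11. Longest linear sequence: 9 (steps 1 to 6, then 9 to 11); steps 7 and 8 form the convergent branch.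

Steps most likely to fail

Step 6. The vinylogous-ester cyclobutenone may need a ring-opening temperature at which ethoxyethyne fragments by retro-ene reaction, or the vinylketene may oligomerise or acylate the product phenol faster than the alkyne traps it. The fallback leaves the benzannulation, sets out from phenol 5 and comes back to the route at target 25. Copper-catalysed coupling of 5 with purchasable 2-bromo-3,5-dimethoxybenzaldehyde (CuI, picolinic acid, K3PO4, DMSO, 90 °C; the bromide is activated by its ortho formyl group and the phenol is unhindered) should give 2-ArO-3,5-dimethoxybenzaldehyde F1. Oxidation with mCPBA to 2-ArO-3,5-dimethoxyphenyl formate F2 and methanolysis should give 2-ArO-3,5-dimethoxyphenol F3, the dimethyl analogue of 16. F3 then takes the place of 16 under the conditions of steps 9 to 11: SNAr with 21 gives 2-(2-ArO-3,5-dimethoxyphenoxy)-5-(2,4,6-trimethoxyphenoxy)isophthalaldehyde F4, twofold Baeyer–Villiger oxidation proceeds through 2-(2-ArO-3,5-dimethoxyphenoxy)-5-(2,4,6-trimethoxyphenoxy)-1,3-phenylene diformate F5 to 2-(2-ArO-3,5-dimethoxyphenoxy)-5-(2,4,6-trimethoxyphenoxy)benzene-1,3-diol F6, and BBr3 dealkylation of F6 gives 25.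

Step 5. Dimerisation or amine-induced oligomerisation of the aryloxyketene may outrun the cycloaddition, and the vinylogous ester may hydrolyse on purification. The fallback avoids the ketene, sets out from phenol 5 and purchasable diethyl squarate, and comes back to the route at 11. LiAlH(OtBu)3 in THF at −78 °C should reduce one carbonyl of the squarate to 2,3-diethoxy-4-hydroxycyclobut-2-en-1-one F7. Catalytic HCl in CH2Cl2 expels ethanol to give 3-ethoxycyclobut-3-ene-1,2-dione F8. NaBH4 with CeCl3 in MeOH at −78 °C should reduce the ketone carbonyl next to the ethoxy-bearing carbon (the other carbonyl is a deactivated vinylogous ester) to 3-ethoxy-4-hydroxycyclobut-2-en-1-one F9. Mitsunobu etherification of F9 with 5 (PPh3, diisopropyl azodicarboxylate, THF, 0 °C) then gives 11; attack at either alpha carbon of the cyclobutenone leads to the same constitution.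

Step 1. The phenoxide is flanked by two methoxy groups and deactivated by the para formyl group, and the bromide is electron-rich, so the coupling may stall and reductive debromination may take over. The fallback sets out from 1 and comes back to the route at 3: Chan–Lam–Evans oxidative coupling of 1 with purchasable 3,4,5-trimethoxyphenylboronic acid (Cu(OAc)2, pyridine, 4 Å molecular sieves, CH2Cl2, air, rt), a room-temperature arylation known to accept phenols with two ortho substituents. No compound outside the list arises (F0).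

Further compounds
F1 | step 6 | 2-[3,5-dimethoxy-4-(3,4,5-trimethoxyphenoxy)phenoxy]-3,5-dimethoxybenzaldehyde | COc1cc(OC)c(Oc2cc(OC)c(Oc3cc(OC)c(OC)c(OC)c3)c(OC)c2)c(C=O)c1
F2 | step 6 | 2-[3,5-dimethoxy-4-(3,4,5-trimethoxyphenoxy)phenoxy]-3,5-dimethoxyphenyl formate | COc1cc(OC)c(Oc2cc(OC)c(Oc3cc(OC)c(OC)c(OC)c3)c(OC)c2)c(OC=O)c1
F3 | step 6 | 2-[3,5-dimethoxy-4-(3,4,5-trimethoxyphenoxy)phenoxy]-3,5-dimethoxyphenol | COc1cc(O)c(Oc2cc(OC)c(Oc3cc(OC)c(OC)c(OC)c3)c(OC)c2)c(OC)c1
F4 | step 6 | 2-(2-ArO-3,5-dimethoxyphenoxy)-5-(2,4,6-trimethoxyphenoxy)isophthalaldehyde | COc1cc(OC)c(Oc2cc(OC)c(Oc3cc(OC)c(OC)c(OC)c3)c(OC)c2)c(Oc2c(C=O)cc(Oc3c(OC)cc(OC)cc3OC)cc2C=O)c1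
F5 | step 6 | 2-(2-ArO-3,5-dimethoxyphenoxy)-5-(2,4,6-trimethoxyphenoxy)-1,3-phenylene diformate | COc1cc(OC)c(Oc2cc(OC)c(Oc3cc(OC)c(OC)c(OC)c3)c(OC)c2)c(Oc2c(OC=O)cc(Oc3c(OC)cc(OC)cc3OC)cc2OC=O)c1
F6 | step 6 | 2-(2-ArO-3,5-dimethoxyphenoxy)-5-(2,4,6-trimethoxyphenoxy)benzene-1,3-diol | COc1cc(OC)c(Oc2cc(OC)c(Oc3cc(OC)c(OC)c(OC)c3)c(OC)c2)c(Oc2c(O)cc(Oc3c(OC)cc(OC)cc3OC)cc2O)c1
F7 | step 5 | 2,3-diethoxy-4-hydroxycyclobut-2-en-1-one (racemic) | CCOC1=C(OCC)C(=O)C1O
F8 | step 5 | 3-ethoxycyclobut-3-ene-1,2-dione | CCOC1=CC(=O)C1=O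
F9 | step 5 | 3-ethoxy-4-hydroxycyclobut-2-en-1-one (racemic) | CCOC1=CC(=O)C1O
F0 | step 1 | none | none
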